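## Structural features

The target is a fully substituted 1H-pyrrole: C2 carries a methyl ester, C5 an acetyl group, and C3 and C4 each carry an indol-3-yl ring through a C(sp2)–C(sp2) bond. It has no stereocentre. The two indoles are the same substituent and differ only through their neighbours (ester side or acetyl side), so a symmetric construction would later have to tell two near-identical acyl groups apart. The fragile parts are the free indoles (N–H and C2 are sensitive to acid, oxidants and electrophiles), the electron-rich pyrrole, and the ester and methyl ketone, which must both survive the last deprotection. The real difficulty is the congested C3–C4 bond between two carbons that each bear an indolyl group, made with the ester already on one flank and the acetyl on the other. The key step uses the fact that C3 sits next to C2, which is at the oxidation level of an α-imino ester, so C3 can be an acceptor as the terminus of a nitrosoalkene. C4 sits next to the C5 ketone, so it can be a donor as an enol ether carbon. The ring nitrogen and the C5 oxygen then stand in a 1,4 relation, which is what a pyrrole closure needs. The three contiguous sp3 centres of the intermediate oxazine disappear on aromatisation.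

## Logic of the disconnections

16 ⇒ 15. The two indole N–S bonds are the last to be cut in the forward direction. The sulfonyl groups are kept until the end because they block N–H, damp the nucleophilicity of indole C2/C3 towards the nitrosoalkene, slow ionisation of the benzylic chloride in 5, and allow palladium chemistry on 6. The demand is that their removal spares a methyl ketone and a methyl ester.

15 ⇒ 12 (through 14 and 13). The N1–C5 bond of the pyrrole is cut and the nitrogen is tied back to oxygen, so the aromatic ring becomes the six-membered N–O ring of 12, in which C6 is the masked C5 ketone. The gain is that all four substituents now sit on a ring that a cycloaddition can assemble. The demand is that N–O cleavage stops at the imine and that the nitrogen finds only one carbonyl to close on.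

12 ⇒ 5 + 10 (through 11). The C4–C5 and O1–C6 bonds of 12 are cut in a retro-[4+2]. This is the only cut that separates the molecule into an ester half and an acetyl half of equal size while giving the two indolyl-bearing carbons opposite polarity. The constitution of 12 agrees with this pattern: C3 carries the ester, C4 and C5 the indolyl groups, C6 the siloxy group and the acetyl carbon. One change to the enol ether partner is made without touching the skeleton or the bonds formed. With a free acetyl, 10 would be a 2-siloxy enone: its reacting carbon would be donor and acceptor at once, and after N–O cleavage the resulting 1,2-dione would offer the nitrogen a second carbonyl, which could close a six-membered ring to a hydroxypyridine. The acetyl is therefore carried as its dimethyl ketal, and the silyl group is tert-butyldimethylsilyl so that 10 and 12 can be purified and 10 used in near-equimolar amount. The demand is that the transient 11 is captured faster than it self-condenses.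

10 ⇒ 8 (through 9). Only the O–Si bond is cut. 8 has a single enolisable position, so the regiochemistry of enol ether formation is not in question; the demand is a silylation that does not ionise the ketal.

8 ⇒ 6 + 7. The bond between indole C3 and the methylene carbon is cut. 7 already holds the whole four-carbon chain with the acetyl masked, and it is a pinacolone-like methyl ketone, the best kind of substrate for mono-arylation. The demand is a base mild enough for the sulfonamide.

5 ⇒ 4. The C=N bond is cut; the oxime comes from the 2-oxo ester, and the demand is that no base is present that would eliminate HCl early.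

4 ⇒ 1 + 2 (through 3). The C2–C3 bond of the propanoate is cut. The aldehyde carbon of 1 becomes the chlorine-bearing carbon, and 2 supplies the ester, the future imine carbon and the chlorine in one reagent. The demand is brief exposure of the N-sulfonyl aldehyde to alkoxide.

## Other disconnections considered

Alternative 1: The cut lies inside both indoles: in each, C3–C3a and N1–C2 are broken. This leads back to methyl 5-acetyl-3,4-bis[(trimethylsilyl)ethynyl]-1H-pyrrole-2-carboxylate A1 and two molecules of 2-iodoaniline A2. Forward, a double Larock heteroannulation under palladium catalysis with carbonate base and a chloride additive would give methyl 5-acetyl-3,4-bis[2-(trimethylsilyl)-1H-indol-3-yl]-1H-pyrrole-2-carboxylate A3, and protodesilylation of both indole C2 positions would give 16.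
- In its favour: the ester/acetyl pattern is fixed on the pyrrole before any indole exists, the silyl groups direct each annulation so the pyrrole ends up at indole C3, and no indole nitrogen needs protection.
- Against it here: A1 needs a 3,4-dihalopyrrole that already carries both acyl groups, followed by two couplings at hindered neighbouring positions. After the first carbopalladation the vinylpalladium intermediate sits next to the second alkyne, so intramolecular insertion could compete with C–N bond formation. The second annulation has to take place beside a bulky 2-silylindole. The acidic pyrrole N–H and the ketone are exposed to hot base.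
- Comparison: on structure it is the equal of the chosen plan, and the better in one respect, since no question arises of which carbonyl the nitrogen closes on. On mechanism the chosen plan is cleaner, because its two partners have only one productive pairing. On step economy the two should be about equal, and the mild final desilylation of A3 is better than a reductive desulfonylation.

Alternative 2: The cut is made at the C2–C3 and C4–C5 bonds at the stage of a six-membered diazine. Dimethyl 1,2,4,5-tetrazine-3,6-dicarboxylate A4 would add across the triple bond of di-tert-butyl 3,3'-(ethyne-1,2-diyl)bis(1H-indole-1-carboxylate) A5. Loss of N2 would give dimethyl 4,5-bis[1-(tert-butoxycarbonyl)indol-3-yl]pyridazine-3,6-dicarboxylate A6, and reductive N–N cleavage with reclosure would contract the ring to dimethyl 3,4-bis[1-(tert-butoxycarbonyl)indol-3-yl]-1H-pyrrole-2,5-dicarboxylate A7.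
- In its favour: A4 is a stable, isolable diene, the cycloaddition is made irreversible by loss of N2, both partners are symmetric so no regiochemistry arises, and the diazine-to-pyrrole contraction is an established reaction type.
- Against it here: A7 has two identical esters, whereas 16 needs an ester and a methyl ketone. One of two equivalent esters would have to be converted, which means a statistical mono-hydrolysis followed by conversion of the acid into a methyl ketone (several extra steps with statistical loss). The hindered diarylalkyne A5 is also a slow dienophile, and heating endangers the carbamates.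
- Comparison: on mechanism it closely parallels the chosen plan (inverse-demand [4+2], then reductive contraction of a six-membered ring), and is the better in that its diene is not a transient species. On structure it is worse, because it gives a symmetric core for an unsymmetric target. On step economy it is worse for the same reason.

Alternative 3: The cut takes out three pyrrole bonds: C3–C4 (made as a C=C bond), C2–C3 and C4–C5. In one flask, aldehyde 1 and 3-(nitromethyl)-1-tosyl-1H-indole A8 would condense under amine catalysis (Henry reaction with dehydration) to 3,3'-(1-nitroethene-1,2-diyl)bis(1-tosyl-1H-indole) A9. Methyl isocyanoacetate A10 and an amidine base would then add (Barton–Zard reaction) and give methyl 3,4-bis(1-tosyl-1H-indol-3-yl)-1H-pyrrole-2-carboxylate A11 with loss of nitrite. Friedel–Crafts acetylation of the only free pyrrole position would then meet the chosen route at 15.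
- In its favour: the pyrrole forms aromatic in one operation with no redox ring contraction, 1 is shared with the chosen route, and the late acetylation has only one pyrrole position to choose.
- Against it here: A8 is an arylnitromethane that needs about three steps from 1 and is prone to side reactions at the nitronate stage. The isocyanoacetate anion must add to the hindered, diaryl-substituted A9. The acetyl group has to be put on a pyrrole that is deactivated by its ester and flanked by an aryl group, under Lewis acid, with two further heteroaromatic rings present.
- Comparison: on step economy it is the better of the two, probably by one step. On structure it is the equal: the unsymmetry is solved by order of events instead of by fragment design. On mechanism both rest on well-precedented reaction types. The chosen plan has the advantage that both acyl groups are in place before the ring forms, so no electrophilic substitution is needed on the assembled tris-heteroaryl.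

Key step: step 5

Remark: 1-tosyl-1H-indole-3-carbaldehyde (1), 3-bromo-1-tosyl-1H-indole (6) and 3,3-dimethoxybutan-2-one (7) are taken as catalogue compounds; tosyl means 4-methylbenzenesulfonyl throughout.

## Route

Step 1
Reactants: 1 1-tosyl-1H-indole-3-carbaldehyde; 2 methyl dichloroacetate
Product: 4 methyl 3-chloro-2-oxo-3-(1-tosyl-1H-indol-3-yl)propanoate, via chloroglycidate 3 (not isolated)
Conditions: NaOMe, MeOH–Et2O, −10 → 0 °C; then toluene, 50 °C
Reagents that add atoms: none
Why: Darzens condensation: the sodium enolate of 2 adds to the aldehyde of 1 and the alkoxide displaces one chloride to give chloroglycidate 3. Its C–Cl bond then ionises with opening of the epoxide towards the indolyl-stabilised carbon and chloride returns there, the known isomerisation of 2-chloroglycidic esters to 3-chloro-2-oxo esters. The new C3 centre is racemic and is erased in step 5; the short, cold exposure to methoxide should spare the sulfonamide.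

Step 2
Reactants: 4 methyl 3-chloro-2-oxo-3-(1-tosyl-1H-indol-3-yl)propanoate
Product: 5 methyl (Z)-3-chloro-2-(hydroxyimino)-3-(1-tosyl-1H-indol-3-yl)propanoate
Conditions: NH2OH·HCl, MeOH–CH2Cl2, rt
Reagents that add atoms: hydroxylamine hydrochloride, Cl.NO
Why: Oxime condensation at the strongly electrophilic 2-oxo ester carbonyl, the standard way to α-halo oximes. With the hydrochloride salt and no added base the benzylic chloride should be neither eliminated nor displaced, and the oxime geometry does not matter for step 5.

Step 3
Reactants: 6 3-bromo-1-tosyl-1H-indole; 7 3,3-dimethoxybutan-2-one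
Product: 8 3,3-dimethoxy-1-(1-tosyl-1H-indol-3-yl)butan-2-one
Conditions: Pd2(dba)3 (cat.), XPhos (cat.), K3PO4, toluene, 80 °C
Reagents that add atoms: none
Why: Palladium-catalysed ketone α-arylation (Buchwald–Hartwig type): zerovalent palladium inserts into the C3–Br bond of 6, the potassium enolate of 7 (enolisable only at its methyl group, a pinacolone-like ketone) replaces bromide on palladium, and C–C reductive elimination follows. The bulky biaryl phosphine and the more hindered product methylene disfavour a second arylation, and phosphate is too poor a nucleophile to attack the sulfonamide.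

Step 4
Reactants: 8 3,3-dimethoxy-1-(1-tosyl-1H-indol-3-yl)butan-2-one
Product: 10 (Z)-3-[2-(tert-butyldimethylsilyloxy)-3,3-dimethoxybut-1-en-1-yl]-1-tosyl-1H-indole, via potassium enolate 9 (not isolated)
Conditions: KN(SiMe3)2, THF, −78 °C; then t-BuMe2SiCl, −78 → 0 °C
Reagents that add atoms: tert-butyldimethylsilyl chloride, CC(C)(C)[Si](C)(C)Cl
Why: Enolate O-silylation: deprotonation can occur only at the indolylmethylene position, the enolate places the indolyl group cis to oxygen to avoid the quaternary ketal carbon (Z), and the hard potassium enolate is silylated on oxygen. An amide base with a silyl chloride is used in place of a silyl triflate so that the dimethyl ketal is not ionised.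

Step 5
Reactants: 5 methyl (Z)-3-chloro-2-(hydroxyimino)-3-(1-tosyl-1H-indol-3-yl)propanoate; 10 (Z)-3-[2-(tert-butyldimethylsilyloxy)-3,3-dimethoxybut-1-en-1-yl]-1-tosyl-1H-indole
Product: 12 methyl rac-(4R,5R,6R)-6-(tert-butyldimethylsilyloxy)-6-(1,1-dimethoxyethyl)-4,5-bis(1-tosyl-1H-indol-3-yl)-5,6-dihydro-4H-1,2-oxazine-3-carboxylate, via nitrosoalkene 11 (not isolated)
Conditions: Na2CO3 (powder, excess), CH2Cl2, rt, 5 (slight excess) added in portions
Reagents that add atoms: none
Why: Carbonate removes HCl from 5 (oxime O–H and C3–Cl, a 1,4-elimination) and releases nitrosoalkene 11 slowly and at low concentration. 11 is an electron-poor O=N–C=C heterodiene whose LUMO is lowered by the ester, and 10 is an electron-rich 2π partner whose HOMO is raised by the siloxy group and is no longer lowered by a conjugated carbonyl because the acetyl is masked; the two should combine in an inverse-electron-demand hetero-Diels–Alder reaction. The closest known reaction type is the [4+2] cycloaddition of α-nitrosoalkenes, generated from α-halo oximes with sodium carbonate, with silyl enol ethers to give 6-siloxy-5,6-dihydro-4H-1,2-oxazines. The oxazine ring is closed by the cycloaddition itself: C4–C5 and O1–C6 form in one bimolecular event, concerted but asynchronous with C–C bonding ahead, and in the stepwise limit the oximate oxygen closes on the siloxy-stabilised cation in a 6-exo-trig sense. The relative configuration of C5 and C6 (indolyl cis to siloxy) follows from suprafacial addition to the Z double bond of 10; that of C4 relative to C5 depends on the geometry of 11 and on endo or exo approach and is not controlled; all three centres are racemic and are destroyed on aromatisation, so the C4 epimer serves equally. The selectivity that matters is regiochemical: the largest LUMO coefficient of 11 and the largest HOMO coefficient of 10 both lie on the indolyl-bearing carbons, so these two carbons bond and the nitroso oxygen goes to the siloxy carbon, and since 11 is the only electrophile and 10 the only nucleophile, only the cross-coupled bond can form. The N-sulfonyl groups keep the indole C2=C3 bonds from competing as 2π partners, and portionwise addition of 5 limits self-condensation of 11.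

Step 6
Reactants: 12 methyl rac-(4R,5R,6R)-6-(tert-butyldimethylsilyloxy)-6-(1,1-dimethoxyethyl)-4,5-bis(1-tosyl-1H-indol-3-yl)-5,6-dihydro-4H-1,2-oxazine-3-carboxylate
Product: 15 methyl 5-acetyl-3,4-bis(1-tosyl-1H-indol-3-yl)-1H-pyrrole-2-carboxylate, via imino ketone 13 (not isolated), via ketal pyrrole 14 (not isolated)
Conditions: Mo(CO)6, MeCN–H2O (15:1), reflux; then 1 M HCl, THF, rt
Reagents that add atoms: water, O
Why: Zerovalent molybdenum cleaves the N–O bond reductively and the C6 silyl hemiketal collapses to the ketone with loss of silanol, giving imino ketone 13; its nitrogen closes on the only free carbonyl (5-exo-trig, Paal–Knorr type) and dehydration gives ketal pyrrole 14, the known reductive ring contraction of 6-siloxy-1,2-oxazines. The ketal is inert while it is next to a carbonyl, becomes acid-labile once attached to the pyrrole, and is then hydrolysed by dilute acid through a pyrrole-stabilised oxocarbenium ion.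

Step 7
Reactants: 15 methyl 5-acetyl-3,4-bis(1-tosyl-1H-indol-3-yl)-1H-pyrrole-2-carboxylate
Product: 16 methyl 5-acetyl-3,4-di(1H-indol-3-yl)-1H-pyrrole-2-carboxylate
Conditions: Mg turnings, MeOH, sonication, rt; aq. NH4Cl
Reagents that add atoms: none
Why: Electron-transfer cleavage of both indole N–S bonds by magnesium in methanol, a standard N-desulfonylation, gives the free indoles and sulfinate. The acidic pyrrole N–H is deprotonated by the magnesium methoxide formed, which makes the acetyl group a vinylogous amide anion that should resist reduction, and the methyl ester can only exchange degenerately with the solvent.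

## Compound list

1 | 1-tosyl-1H-indole-3-carbaldehyde | O=Cc1cn(S(=O)(=O)c2ccc(C)cc2)c2ccccc12 | starting material
2 | methyl dichloroacetate | COC(=O)C(Cl)Cl | starting material
3 | methyl 2-chloro-3-(1-tosyl-1H-indol-3-yl)oxirane-2-carboxylate (racemic; both diastereomers) | COC(=O)C1(Cl)OC1c1cn(S(=O)(=O)c2ccc(C)cc2)c2ccccc12 | intermediate
4 | methyl 3-chloro-2-oxo-3-(1-tosyl-1H-indol-3-yl)propanoate (racemic) | COC(=O)C(=O)C(Cl)c1cn(S(=O)(=O)c2ccc(C)cc2)c2ccccc12 | intermediate
5 | methyl (Z)-3-chloro-2-(hydroxyimino)-3-(1-tosyl-1H-indol-3-yl)propanoate (racemic; the E oxime serves equally) | COC(=O)/C(=N/O)C(Cl)c1cn(S(=O)(=O)c2ccc(C)cc2)c2ccccc12 | intermediate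
6 | 3-bromo-1-tosyl-1H-indole | Brc1cn(S(=O)(=O)c2ccc(C)cc2)c2ccccc12 | starting material
7 | 3,3-dimethoxybutan-2-one | CC(=O)C(C)(OC)OC | starting material
8 | 3,3-dimethoxy-1-(1-tosyl-1H-indol-3-yl)butan-2-one | CC(OC)(OC)C(=O)Cc1cn(S(=O)(=O)c2ccc(C)cc2)c2ccccc12 | intermediate
9 | potassium (Z)-3,3-dimethoxy-1-(1-tosyl-1H-indol-3-yl)but-1-en-2-olate | CC(OC)(OC)/C([O-])=C/c1cn(S(=O)(=O)c2ccc(C)cc2)c2ccccc12.[K+] | intermediate
10 | (Z)-3-[2-(tert-butyldimethylsilyloxy)-3,3-dimethoxybut-1-en-1-yl]-1-tosyl-1H-indole | CC(OC)(OC)/C(O[Si](C)(C)C(C)(C)C)=C/c1cn(S(=O)(=O)c2ccc(C)cc2)c2ccccc12 | intermediate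
11 | methyl 2-nitroso-3-(1-tosyl-1H-indol-3-yl)prop-2-enoate (alkene geometry not defined) | COC(=O)C(N=O)=Cc1cn(S(=O)(=O)c2ccc(C)cc2)c2ccccc12 | intermediate
12 | methyl rac-(4R,5R,6R)-6-(tert-butyldimethylsilyloxy)-6-(1,1-dimethoxyethyl)-4,5-bis(1-tosyl-1H-indol-3-yl)-5,6-dihydro-4H-1,2-oxazine-3-carboxylate (racemic; C5 indolyl cis to the C6 siloxy group and trans to the C4 indolyl; one enantiomer drawn) | COC(=O)C1=NO[C@](O[Si](C)(C)C(C)(C)C)(C(C)(OC)OC)[C@@H](c2cn(S(=O)(=O)c3ccc(C)cc3)c3ccccc23)[C@@H]1c1cn(S(=O)(=O)c2ccc(C)cc2)c2ccccc12 | intermediate
13 | methyl 2-imino-6,6-dimethoxy-5-oxo-3,4-bis(1-tosyl-1H-indol-3-yl)heptanoate (C3 and C4 configuration inherited from 12, of no consequence) | COC(=O)C(=N)C(c1cn(S(=O)(=O)c2ccc(C)cc2)c2ccccc12)C(c1cn(S(=O)(=O)c2ccc(C)cc2)c2ccccc12)C(=O)C(C)(OC)OC | intermediate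
14 | methyl 5-(1,1-dimethoxyethyl)-3,4-bis(1-tosyl-1H-indol-3-yl)-1H-pyrrole-2-carboxylate | COC(=O)c1[nH]c(C(C)(OC)OC)c(-c2cn(S(=O)(=O)c3ccc(C)cc3)c3ccccc23)c1-c1cn(S(=O)(=O)c2ccc(C)cc2)c2ccccc12 | intermediate
15 | methyl 5-acetyl-3,4-bis(1-tosyl-1H-indol-3-yl)-1H-pyrrole-2-carboxylate | COC(=O)c1[nH]c(C(C)=O)c(-c2cn(S(=O)(=O)c3ccc(C)cc3)c3ccccc23)c1-c1cn(S(=O)(=O)c2ccc(C)cc2)c2ccccc12 | intermediate
16 | methyl 5-acetyl-3,4-di(1H-indol-3-yl)-1H-pyrrole-2-carboxylate | COC(=O)c1[nH]c(C(C)=O)c(-c2c[nH]c3ccccc23)c1-c1c[nH]c2ccccc12 | target

## Step count and least certain steps

Total: 7 steps. Longest linear sequence: 5 steps (steps 3, 4, 5, 6, 7; the branch through steps 1 and 2 is equally long).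

Step 5 (key step). The most likely failure is self-condensation of the transient nitrosoalkene outrunning its capture. The attacking enol ether carbon is trisubstituted and lies between an indolyl group and a quaternary ketal carbon, and both new bonds form at crowded centres. Fallback: make the same C–C bond by anionic conjugate addition instead of cycloaddition. It sets out from 8 and 5. 8 is converted with KN(SiMe3)2 in THF at −78 °C into enolate 9 (two equivalents), and 5 is added. The first equivalent releases 11 and the second adds to its indolyl-bearing carbon, the known Michael addition of ketone enolates to nitrosoalkenes made in situ. After protonation this gives methyl 2-(hydroxyimino)-6,6-dimethoxy-5-oxo-3,4-bis(1-tosyl-1H-indol-3-yl)heptanoate F1 (in equilibrium with its cyclic hemiketal). Under the conditions of step 6 F1 should lose the oxime N–O bond and close in the same way, so the fallback comes back to the route at 15.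

Step 3. The likely failures are slow coupling at the hindered enolate, with hydrodebromination of 6 taking over, and base-induced loss of the sulfonyl group on prolonged heating. Fallback: change the nucleophile from a base-generated enolate to a preformed neutral enol silane. It sets out from 7 and 6. 7 is converted with LiN(i-Pr)2 and Me3SiCl into [(3,3-dimethoxybut-1-en-2-yl)oxy]trimethylsilane F2, which is coupled with 6 using PdCl2[P(o-tolyl)3]2 and Bu3SnF in hot toluene (arylation through a tin enolate formed in the flask, no free base). The fallback comes back at 8.

Step 6. The likely failures are hydrolysis of the N–H imine of 13 to the 2-oxo ester in the hot aqueous medium before it can close, and stalling of N–O cleavage at the fully substituted C6. Fallback: reduce fully and re-oxidise, without water. It sets out from 12. Hydrogenolysis (H2, Pd/C, MeOH, rt) cleaves N–O and reduces C=N; the amino ketone closes to methyl 5-(1,1-dimethoxyethyl)-3,4-bis(1-tosyl-1H-indol-3-yl)-3,4-dihydro-2H-pyrrole-2-carboxylate F3, whose hindered C=N bond should resist further reduction. Dehydrogenation with DDQ in toluene then gives the pyrrole, and the fallback comes back at 14, which is hydrolysed to 15 as in step 6.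

Step 1. The likely failures are methoxide attack at sulfur of the electron-poor N-sulfonyl aldehyde (loss of the protecting group) and an incomplete chlorine shift in 3. Fallback: avoid alkoxide and the glycidate altogether. It sets out from 1. Horner–Wadsworth–Emmons olefination with methyl 2-(tert-butyldimethylsilyloxy)-2-(dimethoxyphosphoryl)acetate (LiN(SiMe3)2, THF, −78 → 0 °C) gives methyl 2-(tert-butyldimethylsilyloxy)-3-(1-tosyl-1H-indol-3-yl)prop-2-enoate F4. Chlorination of this silyl enol ether with N-chlorosuccinimide in CH2Cl2 puts chlorine on the indolyl-bearing carbon and frees the ketone, and the fallback comes back at 4.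

## Further compounds

F1 | step 5 | methyl 2-(hydroxyimino)-6,6-dimethoxy-5-oxo-3,4-bis(1-tosyl-1H-indol-3-yl)heptanoate (diastereomer mixture) | COC(=O)C(=NO)C(c1cn(S(=O)(=O)c2ccc(C)cc2)c2ccccc12)C(c1cn(S(=O)(=O)c2ccc(C)cc2)c2ccccc12)C(=O)C(C)(OC)OC
F2 | step 3 | [(3,3-dimethoxybut-1-en-2-yl)oxy]trimethylsilane | C=C(O[Si](C)(C)C)C(C)(OC)OC
F3 | step 6 | methyl 5-(1,1-dimethoxyethyl)-3,4-bis(1-tosyl-1H-indol-3-yl)-3,4-dihydro-2H-pyrrole-2-carboxylate (diastereomer mixture) | COC(=O)C1N=C(C(C)(OC)OC)C(c2cn(S(=O)(=O)c3ccc(C)cc3)c3ccccc23)C1c1cn(S(=O)(=O)c2ccc(C)cc2)c2ccccc12
F4 | step 1 | methyl 2-(tert-butyldimethylsilyloxy)-3-(1-tosyl-1H-indol-3-yl)prop-2-enoate (alkene geometry not defined) | COC(=O)C(O[Si](C)(C)C(C)(C)C)=Cc1cn(S(=O)(=O)c2ccc(C)cc2)c2ccccc12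
A1 | alternative 1 | methyl 5-acetyl-3,4-bis[(trimethylsilyl)ethynyl]-1H-pyrrole-2-carboxylate | COC(=O)c1[nH]c(C(C)=O)c(C#C[Si](C)(C)C)c1C#C[Si](C)(C)C
A2 | alternative 1 | 2-iodoaniline | Nc1ccccc1I
A3 | alternative 1 | methyl 5-acetyl-3,4-bis[2-(trimethylsilyl)-1H-indol-3-yl]-1H-pyrrole-2-carboxylate | COC(=O)c1[nH]c(C(C)=O)c(-c2c([Si](C)(C)C)[nH]c3ccccc23)c1-c1c([Si](C)(C)C)[nH]c2ccccc12
A4 | alternative 2 | dimethyl 1,2,4,5-tetrazine-3,6-dicarboxylate | COC(=O)c1nnc(C(=O)OC)nn1
A5 | alternative 2 | di-tert-butyl 3,3'-(ethyne-1,2-diyl)bis(1H-indole-1-carboxylate) | CC(C)(C)OC(=O)n1cc(C#Cc2cn(C(=O)OC(C)(C)C)c3ccccc23)c2ccccc12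
A6 | alternative 2 | dimethyl 4,5-bis[1-(tert-butoxycarbonyl)indol-3-yl]pyridazine-3,6-dicarboxylate | COC(=O)c1nnc(C(=O)OC)c(-c2cn(C(=O)OC(C)(C)C)c3ccccc23)c1-c1cn(C(=O)OC(C)(C)C)c2ccccc12
A7 | alternative 2 | dimethyl 3,4-bis[1-(tert-butoxycarbonyl)indol-3-yl]-1H-pyrrole-2,5-dicarboxylate | COC(=O)c1[nH]c(C(=O)OC)c(-c2cn(C(=O)OC(C)(C)C)c3ccccc23)c1-c1cn(C(=O)OC(C)(C)C)c2ccccc12
A8 | alternative 3 | 3-(nitromethyl)-1-tosyl-1H-indole | O=[N+]([O-])Cc1cn(S(=O)(=O)c2ccc(C)cc2)c2ccccc12
A9 | alternative 3 | 3,3'-(1-nitroethene-1,2-diyl)bis(1-tosyl-1H-indole) (alkene geometry not defined) | O=[N+]([O-])C(=Cc1cn(S(=O)(=O)c2ccc(C)cc2)c2ccccc12)c1cn(S(=O)(=O)c2ccc(C)cc2)c2ccccc12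
A10 | alternative 3 | methyl isocyanoacetate | [C-]#[N+]CC(=O)OC
A11 | alternative 3 | methyl 3,4-bis(1-tosyl-1H-indol-3-yl)-1H-pyrrole-2-carboxylate | COC(=O)c1[nH]cc(-c2cn(S(=O)(=O)c3ccc(C)cc3)c3ccccc23)c1-c1cn(S(=O)(=O)c2ccc(C)cc2)c2ccccc12
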